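**Retrosynthetic overview**
1. Target 15 ⇒ p-hydroxyphenacyl acetate 13 by a photo-Favorskii 1,2-aryl shift. Light makes the aryl–C2 bond, the aroyl carbon becomes the free C1 acid (so the C4 methyl ester never has to be differentiated), and C2 is set under control of C3.
2. 13 ⇒ aryl Grignard reagent 10 + Weinreb amide 8 (C1 of a 3-benzylmalate), then O-acetylation and desilylation.
3. 8 ⇒ dimethyl (S)-malate 4 (chiral pool; its carbinol centre sets C3 in a Fráter–Seebach alkylation) + benzylic bromide 3; the prenyl group enters by Stille coupling at the aryl bromide.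
4. No ring is built; the only ring formed is the transient spiro-cyclopropanone 14 of the photochemical step, opened by water in the same flask.

Assumptions: TBS = tert-butyldimethylsilyl. Locants C1–C4 in the text follow the target's butanedioic acid chain (C1 CO2H, C2 aryl-bearing CH, C3 benzyl-bearing CH, C4 CO2Me). The target SMILES is read as (2R,3R).

**Route**

Step 1
Reactants: 1 2-bromo-5-methylphenol
Product: 2 (2-bromo-5-methylphenoxy)(tert-butyl)dimethylsilane
Conditions: TBSCl (1.2 equiv), imidazole (2.2 equiv), DMF, rt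
Reagents that add atoms: tert-butyl(chloro)dimethylsilane (TBSCl), CC(C)(C)[Si](C)(C)Cl
Why: Imidazole-promoted O-silylation masks the acidic phenol for the radical bromination and the dianion alkylation; no stereocenter is involved.

Step 2
Reactants: 2 (2-bromo-5-methylphenoxy)(tert-butyl)dimethylsilane
Product: 3 [2-bromo-5-(bromomethyl)phenoxy](tert-butyl)dimethylsilane
Conditions: NBS (1.05 equiv), AIBN (5 mol%), PhCF3, 85 °C
Reagents that add atoms: N-bromosuccinimide, O=C1CCC(=O)N1Br
Why: Wohl–Ziegler bromination takes the only benzylic C–H position, and the non-polar medium suppresses ring bromination of the bromine-deactivated arene; no stereocenter is involved.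

Step 3
Reactants: 3 [2-bromo-5-(bromomethyl)phenoxy](tert-butyl)dimethylsilane; 4 dimethyl (S)-malate
Product: 6 dimethyl (2S,3R)-3-{[4-bromo-3-(tert-butyldimethylsilyloxy)phenyl]methyl}-2-hydroxybutanedioate, via dilithium alkoxide enolate 5 (not isolated)
Conditions: 4 (1.3 equiv), LiN(SiMe3)2 (2.7 equiv), THF, −78 to −20 °C; then 3 (1.0 equiv), −78 to −5 °C, 14 h; AcOH quench at −60 °C
Reagents that add atoms: lithium bis(trimethylsilyl)amide, [Li+].C[Si](C)(C)[N-][Si](C)(C)C (its lithium sits only in intermediate 5; nothing from it remains in 6)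
Why: Fráter–Seebach alkylation: in the lithium-chelated alkoxide enolate 5 the bromide attacks the enolate face opposite the C1 ester group held on the chelate ring, so the bought (2S) carbinol centre sets (3R) (anti, typically about 10:1; the minor isomer is removed by chromatography).

Step 4
Reactants: 6 dimethyl (2S,3R)-3-{[4-bromo-3-(tert-butyldimethylsilyloxy)phenyl]methyl}-2-hydroxybutanedioate
Product: 7 dimethyl (2S,3R)-3-{[3-(tert-butyldimethylsilyloxy)-4-(3-methylbut-2-en-1-yl)phenyl]methyl}-2-hydroxybutanedioate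
Conditions: tributyl(3-methylbut-2-en-1-yl)stannane (1.3 equiv), Pd(PPh3)4 (5 mol%), degassed DMF, 90 °C; tin removed on KF/silica
Reagents that add atoms: tributyl(3-methylbut-2-en-1-yl)stannane, CC(C)=CC[Sn](CCCC)(CCCC)CCCC
Why: Stille coupling (oxidative addition into the aryl C–Br bond, transmetalation of the allylic stannane, reductive elimination) gives the linear prenyl arene under neutral conditions that leave the hydroxy diester and both stereocenters untouched.

Step 5
Reactants: 7 dimethyl (2S,3R)-3-{[3-(tert-butyldimethylsilyloxy)-4-(3-methylbut-2-en-1-yl)phenyl]methyl}-2-hydroxybutanedioate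
Product: 8 methyl (2R,3S)-2-{[3-(tert-butyldimethylsilyloxy)-4-(3-methylbut-2-en-1-yl)phenyl]methyl}-3-hydroxy-4-[methoxy(methyl)amino]-4-oxobutanoate
Conditions: Me(MeO)NH·HCl (3 equiv), AlMe3 (3 equiv), CH2Cl2, 0 °C to rt; cold 1 M HCl work-up
Reagents that add atoms: N,O-dimethylhydroxylamine hydrochloride, CNOC.Cl
Why: Weinreb amidation with the aluminium amide: the aluminium alkoxide of the C2 hydroxyl activates the neighbouring C1 ester while the α-branched C4 ester reacts much more slowly, and the Lewis-acidic medium does not enolise either stereocenter.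

Step 6
Reactants: 8 methyl (2R,3S)-2-{[3-(tert-butyldimethylsilyloxy)-4-(3-methylbut-2-en-1-yl)phenyl]methyl}-3-hydroxy-4-[methoxy(methyl)amino]-4-oxobutanoate; 9 (4-bromophenoxy)(tert-butyl)dimethylsilane
Product: 11 methyl (2R,3S)-4-[4-(tert-butyldimethylsilyloxy)phenyl]-2-{[3-(tert-butyldimethylsilyloxy)-4-(3-methylbut-2-en-1-yl)phenyl]methyl}-3-hydroxy-4-oxobutanoate, via aryl Grignard reagent 10 (not isolated)
Conditions: 9 (3 equiv), Mg turnings (3.3 equiv), THF, 50 °C; then 8 in THF, −20 to 0 °C; aq NH4Cl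
Reagents that add atoms: magnesium, [Mg] (held only in intermediate 10; nothing from it remains in 11)
Why: Weinreb ketone synthesis: one equivalent of 10 deprotonates the hydroxyl, a second adds to the amide to give a magnesium-chelated tetrahedral adduct that collapses to the ketone only on quench, and the α-branched methyl ester is left alone at or below 0 °C; the stereocenters are untouched.

Step 7
Reactants: 11 methyl (2R,3S)-4-[4-(tert-butyldimethylsilyloxy)phenyl]-2-{[3-(tert-butyldimethylsilyloxy)-4-(3-methylbut-2-en-1-yl)phenyl]methyl}-3-hydroxy-4-oxobutanoate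
Product: 12 methyl (2R,3S)-3-acetoxy-4-[4-(tert-butyldimethylsilyloxy)phenyl]-2-{[3-(tert-butyldimethylsilyloxy)-4-(3-methylbut-2-en-1-yl)phenyl]methyl}-4-oxobutanoate
Conditions: Ac2O (2 equiv), pyridine (4 equiv), DMAP (0.1 equiv), CH2Cl2, 0 °C to rt
Reagents that add atoms: acetic anhydride, CC(=O)OC(C)=O
Why: DMAP-catalysed acetylation turns the hydroxyl into the carboxylate leaving group the photoreaction needs; pyridine is too weak to cause β-elimination across C2–C3, and any epimerisation at C2 is harmless because step 8 planarises that carbon.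

Step 8
Reactants: 12 methyl (2R,3S)-3-acetoxy-4-[4-(tert-butyldimethylsilyloxy)phenyl]-2-{[3-(tert-butyldimethylsilyloxy)-4-(3-methylbut-2-en-1-yl)phenyl]methyl}-4-oxobutanoate
Product: 15 (2R,3R)-2-(4-hydroxyphenyl)-3-{[3-hydroxy-4-(3-methylbut-2-en-1-yl)phenyl]methyl}-4-methoxy-4-oxobutanoic acid, via bis-phenol acetate 13 (not isolated), via spirodienedione 14 (not isolated)
Conditions: Bu4NF·3H2O (2.4 equiv), AcOH (3 equiv), MeCN, 0 °C to rt, 1 h; then H2O added to MeCN/H2O 1:1 (2 mM), Ar-sparged, hν 300–313 nm (Pyrex), 15 °C; dilute HCl, EtOAc; reverse-phase HPLC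
Reagents that add atoms: water, O
Why: Proposed new method: buffered fluoride frees both phenols, then the triplet p-hydroxyphenacyl chromophore of 13 loses acetate with water-assisted phenol deprotonation to give a planar oxyallyl–phenoxy biradical (the lowest triplet is π,π*, so γ-hydrogen abstraction from the benzylic CH2 is slow), which after intersystem crossing closes C2 onto the ipso carbon to spirodienedione 14 through a Felkin-type transition state (forming bond anti to the C3–CH2Ar bond, the largest group and best σ-donor; C3–H on the side of the acyl carbon; C4 ester anti to C1), setting (2R) under control of C3 before water opens the cyclopropanone with rearomatisation to the C1 acid; the closest known reaction is the photo-Favorskii rearrangement of p-hydroxyphenacyl esters, established for unbranched and simple α-alkyl cases where the α-carbon emerges without stereocontrol, and not yet shown on an α,β-branched substrate with a controlling β-stereocenter.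

**Compound list**
1 | 2-bromo-5-methylphenol | Cc1ccc(Br)c(O)c1 | starting material
2 | (2-bromo-5-methylphenoxy)(tert-butyl)dimethylsilane | Cc1ccc(Br)c(O[Si](C)(C)C(C)(C)C)c1 | intermediate
3 | [2-bromo-5-(bromomethyl)phenoxy](tert-butyl)dimethylsilane | BrCc1ccc(Br)c(O[Si](C)(C)C(C)(C)C)c1 | intermediate
4 | dimethyl (S)-malate [dimethyl (2S)-2-hydroxybutanedioate] | COC(=O)[C@@H](O)CC(=O)OC | starting material
5 | dilithium (2S,3E)-1,4-dimethoxy-1-oxobut-3-ene-2,4-bis(olate) (chelated alkoxide enolate of 4) | [Li+].[Li+].COC(=O)[C@@H]([O-])/C=C(/OC)[O-] | intermediate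
6 | dimethyl (2S,3R)-3-{[4-bromo-3-(tert-butyldimethylsilyloxy)phenyl]methyl}-2-hydroxybutanedioate | COC(=O)[C@@H](O)[C@@H](Cc1ccc(Br)c(O[Si](C)(C)C(C)(C)C)c1)C(=O)OC | intermediate
7 | dimethyl (2S,3R)-3-{[3-(tert-butyldimethylsilyloxy)-4-(3-methylbut-2-en-1-yl)phenyl]methyl}-2-hydroxybutanedioate | COC(=O)[C@@H](O)[C@@H](Cc1ccc(CC=C(C)C)c(O[Si](C)(C)C(C)(C)C)c1)C(=O)OC | intermediate
8 | methyl (2R,3S)-2-{[3-(tert-butyldimethylsilyloxy)-4-(3-methylbut-2-en-1-yl)phenyl]methyl}-3-hydroxy-4-[methoxy(methyl)amino]-4-oxobutanoate (carbinol carbon S; benzyl-bearing carbon R) | CON(C)C(=O)[C@@H](O)[C@@H](Cc1ccc(CC=C(C)C)c(O[Si](C)(C)C(C)(C)C)c1)C(=O)OC | intermediate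
9 | (4-bromophenoxy)(tert-butyl)dimethylsilane | CC(C)(C)[Si](C)(C)Oc1ccc(Br)cc1 | starting material
10 | [4-(tert-butyldimethylsilyloxy)phenyl]magnesium bromide | CC(C)(C)[Si](C)(C)Oc1ccc([Mg]Br)cc1 | intermediate
11 | methyl (2R,3S)-4-[4-(tert-butyldimethylsilyloxy)phenyl]-2-{[3-(tert-butyldimethylsilyloxy)-4-(3-methylbut-2-en-1-yl)phenyl]methyl}-3-hydroxy-4-oxobutanoate | O=C(c1ccc(O[Si](C)(C)C(C)(C)C)cc1)[C@@H](O)[C@@H](Cc1ccc(CC=C(C)C)c(O[Si](C)(C)C(C)(C)C)c1)C(=O)OC | intermediate
12 | methyl (2R,3S)-3-acetoxy-4-[4-(tert-butyldimethylsilyloxy)phenyl]-2-{[3-(tert-butyldimethylsilyloxy)-4-(3-methylbut-2-en-1-yl)phenyl]methyl}-4-oxobutanoate | O=C(c1ccc(O[Si](C)(C)C(C)(C)C)cc1)[C@@H](OC(C)=O)[C@@H](Cc1ccc(CC=C(C)C)c(O[Si](C)(C)C(C)(C)C)c1)C(=O)OC | intermediate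
13 | methyl (2R,3S)-3-acetoxy-4-(4-hydroxyphenyl)-2-{[3-hydroxy-4-(3-methylbut-2-en-1-yl)phenyl]methyl}-4-oxobutanoate | O=C(c1ccc(O)cc1)[C@@H](OC(C)=O)[C@@H](Cc1ccc(CC=C(C)C)c(O)c1)C(=O)OC | intermediate
14 | methyl (2R)-2-[(2R)-1,6-dioxospiro[2.5]octa-4,7-dien-2-yl]-3-[3-hydroxy-4-(3-methylbut-2-en-1-yl)phenyl]propanoate | COC(=O)[C@H](Cc1ccc(CC=C(C)C)c(O)c1)[C@H]1C(=O)C12C=CC(=O)C=C2 | intermediate
15 | (2R,3R)-2-(4-hydroxyphenyl)-3-{[3-hydroxy-4-(3-methylbut-2-en-1-yl)phenyl]methyl}-4-methoxy-4-oxobutanoic acid (CNP0437978.2) | COC(=O)[C@H](Cc1ccc(CC=C(C)C)c(O)c1)[C@@H](C(=O)O)c1ccc(O)cc1 | target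

**Step count and risks**
Total steps: 8. Longest linear sequence: 8 (1 → 2 → 3 → 6 → 7 → 8 → 11 → 12 → 15).

Step 8 (the proposed photo-Favorskii step) is the most likely to fail. The facial selectivity at C2 rests on acyclic control and may be only moderate (I estimate about 3–5:1), with the epimer removed by HPLC. Loss of the C3 proton from the oxyallyl intermediate would give the aroyl acrylate. Decarbonylation of 14 competes if the water content is low. The free phenol of the benzyl ring may quench the triplet; keeping that silyl ether on during irradiation and removing it afterwards would test this, at the cost of one step. The fallback uses known chemistry, sets out from 7 and returns at 15. Mitsunobu inversion of the carbinol (4-nitrobenzoic acid, PPh3, DIAD) gives dimethyl (2R,3R)-2-(4-nitrobenzoyloxy)-3-(arylmethyl)butanedioate F1. LiOH (THF/H2O, 0 °C) cleaves the nitrobenzoate and the activated C1 methyl ester to the (2R,3R) hydroxy acid F2. MsCl/Et3N followed by aqueous work-up gives the α-mesyloxy acid F3. Its magnesium carboxylate is arylated with inversion by the diarylcuprate made from 10 and CuBr·SMe2 (copper-mediated displacement of α-sulfonyloxy carboxylic acid derivatives, the type used for 2-arylpropanoic acids; the β-branch makes this displacement slow) to give the bis-silyl (2R,3R) acid F4. Bu4NF/AcOH then gives 15. The double inversion delivers the same C2 configuration stereospecifically.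

Step 5 (regioselective amidation) may give amide at C4 or at both esters. The fallback sets out from 3 and returns at 8, with the amide placed before the alkylation so that only one carbonyl can react. Commercial (S)-2-(2,2-dimethyl-5-oxo-1,3-dioxolan-4-yl)acetic acid F5 (the acetonide of L-malic acid, in which only C1 is an activated ester) is opened with Me(MeO)NH·HCl/iPrMgCl, losing acetone, to (3S)-3-hydroxy-4-[methoxy(methyl)amino]-4-oxobutanoic acid F6. MeI/KHCO3 in DMF gives its methyl ester F7. Fráter–Seebach alkylation of F7 with 3 (LiN(SiMe3)2, 2.1 equiv) gives the bromoaryl Weinreb amide F8. Stille prenylation as in step 4 then gives 8.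

Step 4 (Stille prenylation) may give the 1,1-dimethylallyl isomer or a migrated double bond through allylic transposition of the stannane. The fallback sets out from 6 and returns at 7. Stille coupling with allyltributylstannane (Pd(PPh3)4, DMF, 90 °C), which has no regiochemical ambiguity, gives the allyl arene F9. Cross-metathesis with excess 2-methylbut-2-ene (second-generation Grubbs catalyst, CH2Cl2, 40 °C) converts allyl into prenyl and gives 7.

**Further compounds**
F1 | step 8 | dimethyl (2R,3R)-2-(4-nitrobenzoyloxy)-3-{[3-(tert-butyldimethylsilyloxy)-4-(3-methylbut-2-en-1-yl)phenyl]methyl}butanedioate | COC(=O)[C@H](OC(=O)c1ccc(cc1)[N+](=O)[O-])[C@@H](Cc1ccc(CC=C(C)C)c(O[Si](C)(C)C(C)(C)C)c1)C(=O)OC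
F2 | step 8 | (2R,3R)-3-{[3-(tert-butyldimethylsilyloxy)-4-(3-methylbut-2-en-1-yl)phenyl]methyl}-2-hydroxy-4-methoxy-4-oxobutanoic acid | OC(=O)[C@H](O)[C@@H](Cc1ccc(CC=C(C)C)c(O[Si](C)(C)C(C)(C)C)c1)C(=O)OC
F3 | step 8 | (2R,3R)-3-{[3-(tert-butyldimethylsilyloxy)-4-(3-methylbut-2-en-1-yl)phenyl]methyl}-2-(methanesulfonyloxy)-4-methoxy-4-oxobutanoic acid | OC(=O)[C@H](OS(C)(=O)=O)[C@@H](Cc1ccc(CC=C(C)C)c(O[Si](C)(C)C(C)(C)C)c1)C(=O)OC
F4 | step 8 | (2R,3R)-2-[4-(tert-butyldimethylsilyloxy)phenyl]-3-{[3-(tert-butyldimethylsilyloxy)-4-(3-methylbut-2-en-1-yl)phenyl]methyl}-4-methoxy-4-oxobutanoic acid | OC(=O)[C@@H](c1ccc(O[Si](C)(C)C(C)(C)C)cc1)[C@@H](Cc1ccc(CC=C(C)C)c(O[Si](C)(C)C(C)(C)C)c1)C(=O)OC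
F5 | step 5 | (S)-2-(2,2-dimethyl-5-oxo-1,3-dioxolan-4-yl)acetic acid | CC1(C)O[C@@H](CC(=O)O)C(=O)O1
F6 | step 5 | (3S)-3-hydroxy-4-[methoxy(methyl)amino]-4-oxobutanoic acid | CON(C)C(=O)[C@@H](O)CC(=O)O
F7 | step 5 | methyl (3S)-3-hydroxy-4-[methoxy(methyl)amino]-4-oxobutanoate | CON(C)C(=O)[C@@H](O)CC(=O)OC
F8 | step 5 | methyl (2R,3S)-2-{[4-bromo-3-(tert-butyldimethylsilyloxy)phenyl]methyl}-3-hydroxy-4-[methoxy(methyl)amino]-4-oxobutanoate | CON(C)C(=O)[C@@H](O)[C@@H](Cc1ccc(Br)c(O[Si](C)(C)C(C)(C)C)c1)C(=O)OC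
F9 | step 4 | dimethyl (2S,3R)-3-{[3-(tert-butyldimethylsilyloxy)-4-(prop-2-en-1-yl)phenyl]methyl}-2-hydroxybutanedioate | COC(=O)[C@@H](O)[C@@H](Cc1ccc(CC=C)c(O[Si](C)(C)C(C)(C)C)c1)C(=O)OC
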